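## Retrosynthetic overview

1. The target is unmasked last by hydrogenolysis of two benzyl ethers on the flavone half.
2. Ring C of the flavanone half is the only ring built. It is closed last, by a catalytic enantioselective 6-endo oxa-Michael addition of a free 2',6'-dihydroxychalcone, which sets C-2 as (S).
3. The chalcone comes from a Claisen–Schmidt condensation of 2',6'-dihydroxy-4'-methoxyacetophenone with a flavone-bearing 4-aryloxybenzaldehyde.
4. The diaryl ether comes from an SNAr reaction of the 3'-OH of 7,4'-di-O-benzylluteolin on 4-fluorobenzaldehyde.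
5. Rings A, C and B of the flavone half are bought intact as luteolin, which is dibenzylated regioselectively.

Assumption: the quinidine-derived squaramide QD-SQ (3-{[3,5-bis(trifluoromethyl)phenyl]amino}-4-{[(9R)-6'-methoxycinchonan-9-yl]amino}cyclobut-3-ene-1,2-dione) is taken to deliver the phenoxide to the Si face of C-β, giving (2S). If the chiroptical data show the opposite sense, its quinine-derived pseudoenantiomer is used in the same step.

## Route

Step 1
Reactants: 1 luteolin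
Product: 3 7-(benzyloxy)-2-[4-(benzyloxy)-3-hydroxyphenyl]-5-hydroxy-4H-chromen-4-one (7,4'-di-O-benzylluteolin), via 7-O-benzylluteolin 2 (not isolated)
Conditions: BnBr (2.1 equiv), K2CO3 (2.2 equiv), DMF, 0 °C to rt, 16 h
Reagents that add atoms: benzyl bromide (BrCc1ccccc1)
Why: Williamson etherification under acidity control: the 7-OH and then the 4'-OH (para-conjugated to the pyranone carbonyl) are the two most acidic phenols of luteolin and are benzylated first, while the less acidic 3'-OH and the chelated 5-OH stay free when the electrophile is limited to about two equivalents.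

Step 2
Reactants: 3 7,4'-di-O-benzylluteolin; 4 4-fluorobenzaldehyde (1.3 equiv)
Product: 5 4-{2-(benzyloxy)-5-[7-(benzyloxy)-5-hydroxy-4-oxo-4H-chromen-2-yl]phenoxy}benzaldehyde
Conditions: K2CO3 (1.5 equiv), DMF, 95 °C, 8 h
Reagents that add atoms: none
Why: SNAr (addition–elimination through a Meisenheimer adduct) of the 3'-phenoxide on the para-formyl-activated aryl fluoride; the chelated 5-OH is too weak a nucleophile to compete and the benzyl ethers are inert to carbonate.

Step 3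
Reactants: 5 aldehyde; 6 1-(2,6-dihydroxy-4-methoxyphenyl)ethan-1-one (1.2 equiv)
Product: 8 (2E)-3-(4-{2-(benzyloxy)-5-[7-(benzyloxy)-5-hydroxy-4-oxo-4H-chromen-2-yl]phenoxy}phenyl)-1-(2,6-dihydroxy-4-methoxyphenyl)prop-2-en-1-one, via aldol adduct 7 (not isolated)
Conditions: KOH (50% aq., 20 equiv), EtOH/THF 2:1, 0 °C to rt, 40 h, argon; then cold dilute aq. HCl to pH 3
Reagents that add atoms: none
Why: Claisen–Schmidt (crossed aldol) condensation of a non-enolisable aldehyde with the ketone enolate, followed by E1cB loss of water to the (E)-enone; in strong base the product rests as the ring-open chalcone phenolate and the flavone is shielded from hydroxide by its 5-phenoxide, so cold acidification releases the chalcone.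

Step 4
Reactants: 8 chalcone
Product: 10 (2S)-2-(4-{2-(benzyloxy)-5-[7-(benzyloxy)-5-hydroxy-4-oxo-4H-chromen-2-yl]phenoxy}phenyl)-5-hydroxy-7-methoxy-2,3-dihydro-4H-chromen-4-one, via flavanone enol 9 (not isolated)
Conditions: QD-SQ (10 mol%), toluene/CH2Cl2 1:1, 4 Å MS, −20 °C, 72 h; AcOH quench at −20 °C, silica plug
Reagents that add atoms: none
Why: Proposed new method: a chalcone-isomerase-like 6-endo-trig oxa-Michael addition under bifunctional Brønsted-base/hydrogen-bond catalysis, in which the quinuclidine nitrogen deprotonates the one non-chelated ortho-phenol (the two phenols are equivalent by aryl–CO rotation), the squaramide N–H pair binds the s-trans enone carbonyl beside the intact 6'-OH chelate and so fixes the enone in the chiral pocket, the ammonium-paired phenoxide adds to the Si face of C-β to set C-2 as (S), and the catalyst then protonates the enolate; the 5-OH···O=C chelate that persists in the product makes ring closure strongly downhill and slows the retro-oxa-Michael racemisation that limits simple 2'-hydroxychalcones; the closest known reaction type is the cinchona-thiourea-catalysed oxa-Michael cyclisation of 3-alkoxycarbonyl-activated 2'-hydroxychalcones, which has not been shown for unactivated free 2',6'-dihydroxychalcones.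

Step 5
Reactants: 10 (2S)-flavanone dibenzyl ether
Product: 13 (2S)-2-(4-{5-(5,7-dihydroxy-4-oxo-4H-chromen-2-yl)-2-hydroxyphenoxy}phenyl)-5-hydroxy-7-methoxy-2,3-dihydro-4H-chromen-4-one, via flavone-7-O-benzyl monoether 11 (not isolated), via catechol-O-benzyl monoether 12 (not isolated)
Conditions: H2 (1 atm), Pd/C (10 wt%), THF/MeOH 1:1, rt, 3 h, stopped at full conversion
Reagents that add atoms: none
Why: Heterogeneous hydrogenolysis of the two benzyl aryl ethers under neutral conditions, which neither enolises nor ring-opens the flavanone, so C-2 stays (S); the aryl methyl ether, the diaryl ether and the flavone enone are inert at 1 atm and room temperature.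

## Compound list

1 | luteolin (2-(3,4-dihydroxyphenyl)-5,7-dihydroxy-4H-chromen-4-one) | O=c1cc(-c2ccc(O)c(O)c2)oc2cc(O)cc(O)c12 | starting material
2 | 7-O-benzylluteolin (7-(benzyloxy)-2-(3,4-dihydroxyphenyl)-5-hydroxy-4H-chromen-4-one) | O=c1cc(-c2ccc(O)c(O)c2)oc2cc(OCc3ccccc3)cc(O)c12 | intermediate
3 | 7,4'-di-O-benzylluteolin (7-(benzyloxy)-2-[4-(benzyloxy)-3-hydroxyphenyl]-5-hydroxy-4H-chromen-4-one) | O=c1cc(-c2ccc(OCc3ccccc3)c(O)c2)oc2cc(OCc3ccccc3)cc(O)c12 | intermediate
4 | 4-fluorobenzaldehyde | O=Cc1ccc(F)cc1 | starting material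
5 | 4-{2-(benzyloxy)-5-[7-(benzyloxy)-5-hydroxy-4-oxo-4H-chromen-2-yl]phenoxy}benzaldehyde | O=Cc1ccc(Oc2cc(-c3cc(=O)c4c(O)cc(OCc5ccccc5)cc4o3)ccc2OCc2ccccc2)cc1 | intermediate
6 | 1-(2,6-dihydroxy-4-methoxyphenyl)ethan-1-one (2',6'-dihydroxy-4'-methoxyacetophenone) | CC(=O)c1c(O)cc(OC)cc1O | starting material
7 | aldol adduct: 3-(4-{2-(benzyloxy)-5-[7-(benzyloxy)-5-hydroxy-4-oxo-4H-chromen-2-yl]phenoxy}phenyl)-1-(2,6-dihydroxy-4-methoxyphenyl)-3-hydroxypropan-1-one (racemic carbinol) | COc1cc(O)c(C(=O)CC(O)c2ccc(Oc3cc(-c4cc(=O)c5c(O)cc(OCc6ccccc6)cc5o4)ccc3OCc3ccccc3)cc2)c(O)c1 | intermediate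
8 | (2E)-3-(4-{2-(benzyloxy)-5-[7-(benzyloxy)-5-hydroxy-4-oxo-4H-chromen-2-yl]phenoxy}phenyl)-1-(2,6-dihydroxy-4-methoxyphenyl)prop-2-en-1-one | COc1cc(O)c(C(=O)/C=C/c2ccc(Oc3cc(-c4cc(=O)c5c(O)cc(OCc6ccccc6)cc5o4)ccc3OCc3ccccc3)cc2)c(O)c1 | intermediate
9 | flavanone enol: (2S)-2-(4-{2-(benzyloxy)-5-[7-(benzyloxy)-5-hydroxy-4-oxo-4H-chromen-2-yl]phenoxy}phenyl)-7-methoxy-2H-chromene-4,5-diol | COc1cc(O)c2c(c1)O[C@H](c1ccc(Oc3cc(-c4cc(=O)c5c(O)cc(OCc6ccccc6)cc5o4)ccc3OCc3ccccc3)cc1)C=C2O | intermediate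
10 | (2S)-2-(4-{2-(benzyloxy)-5-[7-(benzyloxy)-5-hydroxy-4-oxo-4H-chromen-2-yl]phenoxy}phenyl)-5-hydroxy-7-methoxy-2,3-dihydro-4H-chromen-4-one | COc1cc(O)c2c(c1)O[C@H](c1ccc(Oc3cc(-c4cc(=O)c5c(O)cc(OCc6ccccc6)cc5o4)ccc3OCc3ccccc3)cc1)CC2=O | intermediate
11 | flavone-7-O-benzyl monoether: (2S)-2-(4-{5-[7-(benzyloxy)-5-hydroxy-4-oxo-4H-chromen-2-yl]-2-hydroxyphenoxy}phenyl)-5-hydroxy-7-methoxy-2,3-dihydro-4H-chromen-4-one | COc1cc(O)c2c(c1)O[C@H](c1ccc(Oc3cc(-c4cc(=O)c5c(O)cc(OCc6ccccc6)cc5o4)ccc3O)cc1)CC2=O | intermediate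
12 | catechol-O-benzyl monoether: (2S)-2-(4-{2-(benzyloxy)-5-(5,7-dihydroxy-4-oxo-4H-chromen-2-yl)phenoxy}phenyl)-5-hydroxy-7-methoxy-2,3-dihydro-4H-chromen-4-one | COc1cc(O)c2c(c1)O[C@H](c1ccc(Oc3cc(-c4cc(=O)c5c(O)cc(O)cc5o4)ccc3OCc3ccccc3)cc1)CC2=O | intermediate
13 | (2S)-2-(4-{5-(5,7-dihydroxy-4-oxo-4H-chromen-2-yl)-2-hydroxyphenoxy}phenyl)-5-hydroxy-7-methoxy-2,3-dihydro-4H-chromen-4-one (CNP0161794.1) | COc1cc(O)c2c(c1)O[C@H](c1ccc(Oc3cc(-c4cc(=O)c5c(O)cc(O)cc5o4)ccc3O)cc1)CC2=O | target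

## Step count and risks

Total steps: 5. Longest linear sequence: 5 steps (1 to 13); 4 and 6 are used as bought.

The three steps most likely to fail are steps 4, 3 and 1.

**Step 4 (the proposed cyclisation).** It may give low ee, a racemic background closure, or amine-induced racemisation of the product. The fallback is the known ester-activated variant; it sets out from ketone 6 and aldehyde 5 and comes back at 10. Ketone 6 is mono-protected (MOMCl 1.0 equiv, iPr2NEt, CH2Cl2, 0 °C; the second phenol is chelated and stays free) to 1-[2-hydroxy-4-methoxy-6-(methoxymethoxy)phenyl]ethan-1-one F7. Its dianion (LiN(SiMe3)2, 3 equiv, THF, −78 °C) is C-acylated with Boc2O to tert-butyl 3-[2-hydroxy-4-methoxy-6-(methoxymethoxy)phenyl]-3-oxopropanoate F8. Knoevenagel condensation of F8 with 5 (piperidine/AcOH cat., toluene, 4 Å MS) gives the alkylidene β-ketoester F9 as an E/Z mixture. A 9-amino-9-deoxy-epi-cinchona 3,5-bis(trifluoromethyl)phenyl thiourea (10 mol%, toluene, −25 °C; the pseudoenantiomer that gives the 2S series) closes F9 by oxa-Michael addition to the flavanone-3-carboxylate F10 (C-3 epimers, kept in the flask). TsOH·H2O in toluene/MeOH at 80 °C then removes the tert-butyl ester with decarboxylation and cleaves the MOM ether, giving 10.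

**Step 3 (Claisen–Schmidt with an unprotected 2,6-dihydroxy ketone).** The trianion forms slowly, and long exposure to concentrated KOH may open the flavone or cause a Cannizzaro reaction. Any racemic flavanone carried into step 4 would also lower the ee. The fallback changes to a protected ketone and a mild base; it sets out from 6 and 5 and comes back at 8. Ketone 6 is converted (NaH 2.5 equiv, MOMCl, DMF, 0 °C) into 1-[4-methoxy-2,6-bis(methoxymethoxy)phenyl]ethan-1-one F5. F5 condenses with 5 within hours (Ba(OH)2·8H2O, MeOH/THF, 40 °C) to the bis-MOM chalcone F6. HCl in MeOH/THF at rt then frees both phenols without heating, giving 8.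

**Step 1 (regioselective dibenzylation of luteolin).** The 4'-O versus 3'-O selectivity may be only moderate, and over- or under-alkylated material would need separation. The fallback builds 3 from scratch with the 3'/4' pattern fixed by the aldehyde. It does not set out from a numbered compound: it replaces luteolin 1 by two other catalogue materials and comes back at 3. Claisen–Schmidt condensation (KOH, EtOH, rt) of 1-[2,4-bis(benzyloxy)-6-hydroxyphenyl]ethan-1-one F1 with 4-(benzyloxy)-3-hydroxybenzaldehyde F2 gives the 2'-hydroxychalcone F3. Oxidative cyclisation (catalytic iodine, DMSO, 120 °C) gives 5,7,4'-tri-O-benzyl-3'-hydroxyflavone F4. Chelation-directed cleavage of the peri 5-O-benzyl ether (BCl3 1.1 equiv, CH2Cl2, −78 °C) then gives 3.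

## Further compounds

F1 | step 1 | 1-[2,4-bis(benzyloxy)-6-hydroxyphenyl]ethan-1-one | CC(=O)c1c(O)cc(OCc2ccccc2)cc1OCc1ccccc1
F2 | step 1 | 4-(benzyloxy)-3-hydroxybenzaldehyde | O=Cc1ccc(OCc2ccccc2)c(O)c1
F3 | step 1 | (2E)-1-[2,4-bis(benzyloxy)-6-hydroxyphenyl]-3-[4-(benzyloxy)-3-hydroxyphenyl]prop-2-en-1-one | O=C(/C=C/c1ccc(OCc2ccccc2)c(O)c1)c1c(O)cc(OCc2ccccc2)cc1OCc1ccccc1
F4 | step 1 | 5,7-bis(benzyloxy)-2-[4-(benzyloxy)-3-hydroxyphenyl]-4H-chromen-4-one | O=c1cc(-c2ccc(OCc3ccccc3)c(O)c2)oc2cc(OCc3ccccc3)cc(OCc3ccccc3)c12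
F5 | step 3 | 1-[4-methoxy-2,6-bis(methoxymethoxy)phenyl]ethan-1-one | CC(=O)c1c(OCOC)cc(OC)cc1OCOC
F6 | step 3 | (2E)-3-(4-{2-(benzyloxy)-5-[7-(benzyloxy)-5-hydroxy-4-oxo-4H-chromen-2-yl]phenoxy}phenyl)-1-[4-methoxy-2,6-bis(methoxymethoxy)phenyl]prop-2-en-1-one | COCOc1cc(OC)cc(OCOC)c1C(=O)/C=C/c1ccc(Oc2cc(-c3cc(=O)c4c(O)cc(OCc5ccccc5)cc4o3)ccc2OCc2ccccc2)cc1
F7 | step 4 | 1-[2-hydroxy-4-methoxy-6-(methoxymethoxy)phenyl]ethan-1-one | CC(=O)c1c(O)cc(OC)cc1OCOC
F8 | step 4 | tert-butyl 3-[2-hydroxy-4-methoxy-6-(methoxymethoxy)phenyl]-3-oxopropanoate | CC(C)(C)OC(=O)CC(=O)c1c(O)cc(OC)cc1OCOC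
F9 | step 4 | tert-butyl 3-(4-{2-(benzyloxy)-5-[7-(benzyloxy)-5-hydroxy-4-oxo-4H-chromen-2-yl]phenoxy}phenyl)-2-[2-hydroxy-4-methoxy-6-(methoxymethoxy)benzoyl]prop-2-enoate (E/Z mixture) | CC(C)(C)OC(=O)C(=Cc1ccc(Oc2cc(-c3cc(=O)c4c(O)cc(OCc5ccccc5)cc4o3)ccc2OCc2ccccc2)cc1)C(=O)c1c(O)cc(OC)cc1OCOC
F10 | step 4 | tert-butyl (2S)-2-(4-{2-(benzyloxy)-5-[7-(benzyloxy)-5-hydroxy-4-oxo-4H-chromen-2-yl]phenoxy}phenyl)-7-methoxy-5-(methoxymethoxy)-4-oxo-3,4-dihydro-2H-chromene-3-carboxylate (C-3 epimers) | COc1cc(OCOC)c2c(c1)O[C@H](c1ccc(Oc3cc(-c4cc(=O)c5c(O)cc(OCc6ccccc6)cc5o4)ccc3OCc3ccccc3)cc1)C(C(=O)OC(C)(C)C)C2=O
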